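**Plan**

1. Retrosynthesis: first the silyl groups come off; then the C4–C4a bond of ring C is cut, which opens ring C to an aryl propargyl ether whose alkyne terminus is the masked C4 carbonyl; then the C2–O1 ether bond is cut to give a ring B alkynol and 2,4-diprenylphloroglucinol; last the three aryl–prenyl bonds and the C2–C3 bond (aldehyde plus acetylene).
2. Forward: ring B is prenylated (Stille) and alkynylated; ring A is diprenylated by two directed ortho-metalations; the halves are joined through O1; the alkyne terminus is oxidised to a silyl ynol ether; ring C is closed last by C4–C4a bond formation; one fluoride step unmasks the C4 ketone and all phenols.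
3. Enabling feature: C4a is the only unsubstituted carbon of ring A and lies ortho to O1 and O5 and para to O7, so it is the single, strongly nucleophilic site for a six-membered closure onto C4.
4. Holding C3–C4 at the alkyne level until that closure leaves no acidic C3–H, so the benzylic C2–O1 bond cannot be lost by β-elimination, and the prenyl groups meet only catalytic acid.
5. Stereochemistry: C2 is set as the R carbinol by catalytic asymmetric alkynylation of the ring B aldehyde and inverted to S in the Mitsunobu etherification; no later step touches it.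

Key step: step 11

Remark: the (R,R)-ProPhenol ligand is assumed to deliver the R alcohol 5; if chiral HPLC and configurational correlation on the first batch show the opposite sense, the (S,S)-ligand is used with no other change.

Step 1
Reactants: 1 5-bromovanillin
Product: 2 3-bromo-5-methoxy-4-(triisopropylsilyloxy)benzaldehyde
Conditions: i-Pr3SiCl, imidazole, DMAP (cat.), DMF, rt to 40 °C
Reagents that add atoms: chlorotriisopropylsilane CC(C)[Si](Cl)(C(C)C)C(C)C
Why: O-silylation of the acidic, hindered phenol gives a TIPS ether that should survive the organometallic steps, carbonate methanolysis and catalytic acid and fall to fluoride at the end.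

Step 2
Reactants: 2 3-bromo-5-methoxy-4-(triisopropylsilyloxy)benzaldehyde
Product: 3 3-methoxy-5-(3-methylbut-2-en-1-yl)-4-(triisopropylsilyloxy)benzaldehyde
Conditions: tributyl(3-methylbut-2-en-1-yl)stannane, Pd(PPh3)4 (5 mol %), LiCl, DMF, 90 °C
Reagents that add atoms: tributyl(3-methylbut-2-en-1-yl)stannane CCCC[Sn](CCCC)(CCCC)CC=C(C)C
Why: Stille coupling of the aryl bromide with the allylic stannane should join the arene to the unsubstituted allyl terminus and give the linear prenyl group under neutral conditions that spare the aldehyde and the silyl ether.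

Step 3
Reactants: 3 3-methoxy-5-(3-methylbut-2-en-1-yl)-4-(triisopropylsilyloxy)benzaldehyde
Product: 5 (1R)-1-[3-methoxy-5-(3-methylbut-2-en-1-yl)-4-(triisopropylsilyloxy)phenyl]prop-2-yn-1-ol, via C-silylated alkynol 4 (not isolated)
Conditions: trimethylsilylacetylene, Me2Zn, (R,R)-ProPhenol (10 mol %), Ph3PO (20 mol %), toluene, 4 °C; then MeOH, K2CO3 (cat.), 0 °C to rt
Reagents that add atoms: trimethylsilylacetylene C#C[Si](C)(C)C
Why: Catalytic enantioselective alkynylation of the aldehyde by a zinc alkynylide held in the dinuclear zinc ProPhenol complex sets the carbinol centre by catalyst control of the aldehyde face, and carbonate methanolysis in the same flask removes only the C-silyl group.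

Step 4
Reactants: 6 phloroglucinol
Product: 7 1,3,5-tris(methoxymethoxy)benzene
Conditions: NaH, MOMCl, DMF, 0 °C to rt
Reagents that add atoms: chloromethyl methyl ether COCCl
Why: Williamson-type O-alkylation of the phenoxides with the hard electrophile MOMCl gives the tris-acetal, which serves both as protecting group and as ortho-directing group.

Step 5
Reactants: 7 1,3,5-tris(methoxymethoxy)benzene
Product: 9 1,3,5-tris(methoxymethoxy)-2-(3-methylbut-2-en-1-yl)benzene, via aryllithium 8 (not isolated)
Conditions: n-BuLi (1.1 equiv), THF, 0 °C; CuBr·SMe2 (10 mol %), prenyl bromide, –78 °C to rt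
Reagents that add atoms: prenyl bromide CC(C)=CCBr
Why: Directed ortho-metalation between two MOM ethers (all three ring positions are equivalent) followed by copper-catalysed SN2 allylation should install the first prenyl group.

Step 6
Reactants: 9 1,3,5-tris(methoxymethoxy)-2-(3-methylbut-2-en-1-yl)benzene
Product: 11 1,3,5-tris(methoxymethoxy)-2,4-bis(3-methylbut-2-en-1-yl)benzene, via aryllithium 10 (not isolated)
Conditions: n-BuLi (1.2 equiv), TMEDA, THF, 0 °C; CuBr·SMe2 (10 mol %), prenyl bromide, –78 °C to rt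
Reagents that add atoms: prenyl bromide CC(C)=CCBr
Why: A second directed ortho-metalation at one of the two equivalent positions flanked by two MOM ethers, then allylation, gives the 2,4-diprenyl pattern and leaves the future C4a as the only ring C–H.

Step 7
Reactants: 11 1,3,5-tris(methoxymethoxy)-2,4-bis(3-methylbut-2-en-1-yl)benzene
Product: 12 2,4-bis(3-methylbut-2-en-1-yl)benzene-1,3,5-triol
Conditions: HCl (3 M in MeOH), 0 °C to rt, under argon
Reagents that add atoms: none
Why: Acid-catalysed acetal exchange with methanol (MOM cleavage) frees the triol under conditions mild enough that the prenyl alkenes should not cyclise onto the neighbouring phenols.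

Step 8
Reactants: 5 (1R)-1-[3-methoxy-5-(3-methylbut-2-en-1-yl)-4-(triisopropylsilyloxy)phenyl]prop-2-yn-1-ol; 12 2,4-bis(3-methylbut-2-en-1-yl)benzene-1,3,5-triol (2.5 equiv)
Product: 13 5-{(1S)-1-[3-methoxy-5-(3-methylbut-2-en-1-yl)-4-(triisopropylsilyloxy)phenyl]prop-2-yn-1-yloxy}-2,4-bis(3-methylbut-2-en-1-yl)benzene-1,3-diol
Conditions: PPh3, DIAD, THF/toluene, –20 to 0 °C
Reagents that add atoms: none
Why: The Mitsunobu etherification displaces the alkoxyphosphonium ion by SN2 with inversion, turning the R carbinol into the S aryl ether; the two equivalent hydroxyls of 12 that are flanked by one prenyl group and H should react before the one between two prenyl groups, and excess 12 suppresses double alkylation.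

Step 9
Reactants: 13 the S ether diol
Product: 14 [5-{(1S)-1-[3-methoxy-5-(3-methylbut-2-en-1-yl)-4-(triisopropylsilyloxy)phenyl]prop-2-yn-1-yloxy}-2,4-bis(3-methylbut-2-en-1-yl)-1,3-phenylene]bis(oxy)bis(tert-butyldimethylsilane)
Conditions: t-BuMe2SiCl, imidazole, DMF, rt
Reagents that add atoms: tert-butyldimethylsilyl chloride CC(C)(C)[Si](C)(C)Cl
Why: Standard phenol silylation caps both remaining phenols so that no O–H can quench the acetylide, the peroxide oxidation or the ketenium ion of the next two steps.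

Step 10
Reactants: 14 the S bis-TBS propargyl ether
Product: 17 triisopropylsilyl ynol ether of 14 (R descriptor by ranking only; spatial arrangement at C2 unchanged), via lithium acetylide 15 (not isolated), via lithium ynolate 16 (not isolated)
Conditions: LiN(SiMe3)2 (2.3 equiv), t-BuOOH (1.1 equiv), THF, –78 to 0 °C; then i-Pr3SiOTf, –78 to 0 °C
Reagents that add atoms: tert-butyl hydroperoxide CC(C)(C)OO; triisopropylsilyl triflate CC(C)[Si](OS(=O)(=O)C(F)(F)F)(C(C)C)C(C)C
Why: Deprotonation of the terminal alkyne and electrophilic oxygen transfer from lithium tert-butyl peroxide to the acetylide carbon give the lithium ynolate, which TIPSOTf silylates on oxygen (ynolate oxidation and O-silylation); C2 is not involved.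

Step 11
Reactants: 17 triisopropylsilyl ynol ether
Product: 19 (2S)-5,7-bis(tert-butyldimethylsilyloxy)-2-[3-methoxy-5-(3-methylbut-2-en-1-yl)-4-(triisopropylsilyloxy)phenyl]-6,8-bis(3-methylbut-2-en-1-yl)-4-(triisopropylsilyloxy)-2H-chromene, via ketenium ion 18 (not isolated)
Conditions: HNTf2 (10 mol %), CH2Cl2, –78 °C; Et3N quench at –78 °C
Reagents that add atoms: none
Why: HNTf2 protonates the siloxyalkyne at C3 to give the silyl ketenium ion 18, C4a of ring A attacks its sp carbon C4, and loss of the C4a proton to the triflimide anion restores aromaticity and returns the acid, so the step is an acid-catalysed isomerisation whose closest known type is the Brønsted acid-promoted carbocyclisation of arene-tethered 1-siloxyalkynes to tetralone silyl enol ethers. Ring C closes in the 6-endo-dig mode, with C3=C4 ending inside the new ring as the enol ether double bond. No stereocentre is formed: C2 is a spectator, and because C3 stays unsaturated and C4 emerges as a silyl enol ether there is no C3–H acidic enough for β-elimination of the O1 aryloxide, so the S configuration should be carried through. The selectivity needed is attack by ring A and not 5-endo closure onto C6' of ring B or capture by a prenyl alkene. C4a is the only unsubstituted carbon of ring A and is ortho to O1 and O5 and para to O7, which makes it far more nucleophilic than ring B, and the prenyl alkenes could reach C4 only through eight-membered rings. Catalytic acid at –78 °C and the amine quench are chosen so that the prenyl groups, the aryl silyl ethers and the doubly activated C2–O1 bond do not ionise.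

Step 12
Reactants: 19 the 4-siloxy-2H-chromene
Product: 20 (2S)-5,7-dihydroxy-2-[4-hydroxy-3-methoxy-5-(3-methylbut-2-en-1-yl)phenyl]-6,8-bis(3-methylbut-2-en-1-yl)chroman-4-one
Conditions: Bu4NF/AcOH (1:1, 5 equiv), THF, 0 °C to rt
Reagents that add atoms: none
Why: Fluoride-mediated desilylation converts the silyl enol ether into the C4 ketone and the three aryl silyl ethers into phenols, and the acetic acid buffer keeps the medium non-basic so that the flavanone should not open to the chalcone and racemise at C2.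

**Compound list**

1 | 5-bromovanillin (3-bromo-4-hydroxy-5-methoxybenzaldehyde) | COc1cc(C=O)cc(Br)c1O | starting material
2 | 3-bromo-5-methoxy-4-(triisopropylsilyloxy)benzaldehyde | COc1cc(C=O)cc(Br)c1O[Si](C(C)C)(C(C)C)C(C)C | intermediate
3 | 3-methoxy-5-(3-methylbut-2-en-1-yl)-4-(triisopropylsilyloxy)benzaldehyde | COc1cc(C=O)cc(CC=C(C)C)c1O[Si](C(C)C)(C(C)C)C(C)C | intermediate
4 | (1S)-1-[3-methoxy-5-(3-methylbut-2-en-1-yl)-4-(triisopropylsilyloxy)phenyl]-3-(trimethylsilyl)prop-2-yn-1-ol, formed as its zinc alkoxide (same spatial arrangement as 5) | COc1cc([C@H](O)C#C[Si](C)(C)C)cc(CC=C(C)C)c1O[Si](C(C)C)(C(C)C)C(C)C | intermediate (not isolated)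
5 | (1R)-1-[3-methoxy-5-(3-methylbut-2-en-1-yl)-4-(triisopropylsilyloxy)phenyl]prop-2-yn-1-ol | COc1cc([C@H](O)C#C)cc(CC=C(C)C)c1O[Si](C(C)C)(C(C)C)C(C)C | intermediate
6 | phloroglucinol (benzene-1,3,5-triol) | Oc1cc(O)cc(O)c1 | starting material
7 | 1,3,5-tris(methoxymethoxy)benzene | COCOc1cc(OCOC)cc(OCOC)c1 | intermediate
8 | 2,4,6-tris(methoxymethoxy)phenyllithium | COCOc1cc(OCOC)c([Li])c(OCOC)c1 | intermediate (not isolated)
9 | 1,3,5-tris(methoxymethoxy)-2-(3-methylbut-2-en-1-yl)benzene | COCOc1cc(OCOC)c(CC=C(C)C)c(OCOC)c1 | intermediate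
10 | 2,4,6-tris(methoxymethoxy)-3-(3-methylbut-2-en-1-yl)phenyllithium | COCOc1c(CC=C(C)C)c(OCOC)c([Li])c(OCOC)c1 | intermediate (not isolated)
11 | 1,3,5-tris(methoxymethoxy)-2,4-bis(3-methylbut-2-en-1-yl)benzene | COCOc1cc(OCOC)c(CC=C(C)C)c(OCOC)c1CC=C(C)C | intermediate
12 | 2,4-bis(3-methylbut-2-en-1-yl)benzene-1,3,5-triol (2,4-diprenylphloroglucinol) | Oc1cc(O)c(CC=C(C)C)c(O)c1CC=C(C)C | intermediate
13 | 5-{(1S)-1-[3-methoxy-5-(3-methylbut-2-en-1-yl)-4-(triisopropylsilyloxy)phenyl]prop-2-yn-1-yloxy}-2,4-bis(3-methylbut-2-en-1-yl)benzene-1,3-diol | COc1cc([C@@H](Oc2cc(O)c(CC=C(C)C)c(O)c2CC=C(C)C)C#C)cc(CC=C(C)C)c1O[Si](C(C)C)(C(C)C)C(C)C | intermediate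
14 | 1,3-bis(tert-butyldimethylsilyl) ether of 13, S at the propargylic carbon | COc1cc([C@@H](Oc2cc(O[Si](C)(C)C(C)(C)C)c(CC=C(C)C)c(O[Si](C)(C)C(C)(C)C)c2CC=C(C)C)C#C)cc(CC=C(C)C)c1O[Si](C(C)C)(C(C)C)C(C)C | intermediate
15 | lithium acetylide of 14 (configuration at the benzylic carbon unchanged) | COc1cc([C@@H](Oc2cc(O[Si](C)(C)C(C)(C)C)c(CC=C(C)C)c(O[Si](C)(C)C(C)(C)C)c2CC=C(C)C)C#C[Li])cc(CC=C(C)C)c1O[Si](C(C)C)(C(C)C)C(C)C | intermediate (not isolated)
16 | lithium ynolate derived from 15 (configuration at the benzylic carbon unchanged) | COc1cc([C@@H](Oc2cc(O[Si](C)(C)C(C)(C)C)c(CC=C(C)C)c(O[Si](C)(C)C(C)(C)C)c2CC=C(C)C)C#CO[Li])cc(CC=C(C)C)c1O[Si](C(C)C)(C(C)C)C(C)C | intermediate (not isolated)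
17 | triisopropylsilyl ynol ether: 1-{(1R)-1-[3,5-bis(tert-butyldimethylsilyloxy)-2,4-bis(3-methylbut-2-en-1-yl)phenoxy]-3-(triisopropylsilyloxy)prop-2-yn-1-yl}-3-methoxy-5-(3-methylbut-2-en-1-yl)-4-(triisopropylsilyloxy)benzene (same spatial arrangement as 14; the siloxyalkynyl group now outranks the aryl group) | COc1cc([C@@H](Oc2cc(O[Si](C)(C)C(C)(C)C)c(CC=C(C)C)c(O[Si](C)(C)C(C)(C)C)c2CC=C(C)C)C#CO[Si](C(C)C)(C(C)C)C(C)C)cc(CC=C(C)C)c1O[Si](C(C)C)(C(C)C)C(C)C | intermediate
18 | O-triisopropylsilyl ketenium triflimide formed by protonation of 17 at C3 (configuration at C2 unchanged) | COc1cc([C@@H](Oc2cc(O[Si](C)(C)C(C)(C)C)c(CC=C(C)C)c(O[Si](C)(C)C(C)(C)C)c2CC=C(C)C)C=C=[O+][Si](C(C)C)(C(C)C)C(C)C)cc(CC=C(C)C)c1O[Si](C(C)C)(C(C)C)C(C)C.[N-](S(=O)(=O)C(F)(F)F)S(=O)(=O)C(F)(F)F | intermediate (not isolated)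
19 | (2S)-5,7-bis(tert-butyldimethylsilyloxy)-2-[3-methoxy-5-(3-methylbut-2-en-1-yl)-4-(triisopropylsilyloxy)phenyl]-6,8-bis(3-methylbut-2-en-1-yl)-4-(triisopropylsilyloxy)-2H-chromene | COc1cc([C@@H]2C=C(O[Si](C(C)C)(C(C)C)C(C)C)c3c(O[Si](C)(C)C(C)(C)C)c(CC=C(C)C)c(O[Si](C)(C)C(C)(C)C)c(CC=C(C)C)c3O2)cc(CC=C(C)C)c1O[Si](C(C)C)(C(C)C)C(C)C | intermediate
20 | (2S)-5,7-dihydroxy-2-[4-hydroxy-3-methoxy-5-(3-methylbut-2-en-1-yl)phenyl]-6,8-bis(3-methylbut-2-en-1-yl)chroman-4-one | COc1cc([C@@H]2CC(=O)c3c(O)c(CC=C(C)C)c(O)c(CC=C(C)C)c3O2)cc(CC=C(C)C)c1O | target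

**Step count and risks**

Total steps: 12. Longest linear sequence: 9 steps (from 6 through steps 4 to 12); the ring B branch from 1 needs 8.

Step 11 (key ring closure). What may go wrong: acid-triggered ionisation of the benzylic, propargylic C2–O1 bond, protonation of a prenyl alkene, or slow closure because the two silyloxy groups at C4 and C5 crowd each other. The fallback sets out from 17 and closes the same bond by a Friedel–Crafts acylation at the carboxylic acid level. Hydration of the ynol ether in wet THF with catalytic pyridinium p-toluenesulfonate should give the triisopropylsilyl ester F1. Oxalyl chloride with catalytic DMF converts the silyl ester directly into the acid chloride F2. SnCl4 in CH2Cl2 at –78 °C should then close ring C at C4a to the tris-silylated flavanone F3, and Bu4NF/AcOH as in step 12 brings the route back at 20.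

Step 10 (ynolate formation). What may go wrong: expulsion of the aryloxide from the ynolate, deprotonation at C2 with loss of configuration, or peroxide attack on the electron-rich ring. The fallback sets out from 14 and avoids any ynolate. Hydroboration of the terminal alkyne with dicyclohexylborane gives the (E)-alkenylborane F4 (not isolated), and oxidation with H2O2 in pH 7 phosphate buffer gives the aldehyde F5. Pinnick oxidation with NaClO2, NaH2PO4 and H2O2 as hypochlorite scavenger gives the acid F6. 1-Chloro-N,N,2-trimethylprop-1-en-1-amine converts it under neutral conditions into the acid chloride F2, which is cyclised with SnCl4 to the flavanone F3 and desilylated as above, coming back at 20.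

Step 8 (Mitsunobu etherification). What may go wrong: partial ionisation of the electron-rich benzylic alkoxyphosphonium ion with erosion of enantiopurity, or double alkylation of the triol. The fallback sets out from aldehyde 3 and lets a catalyst set C2 during C–O bond formation. Ethynylmagnesium bromide followed by methyl chloroformate in the same flask gives the racemic propargylic methyl carbonate F7. Copper-catalysed enantioconvergent propargylic etherification with triol 12 (CuOTf·0.5C6H6, a chiral 2,6-bis(4-phenyl-oxazolin-2-yl)pyridine ligand, i-Pr2NEt, MeOH, –20 °C) proceeds through a copper allenylidene attacked at its γ-carbon by the phenol oxygen and comes back at 13.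

Further compounds
F1 | step 11 | triisopropylsilyl (3S)-3-[3,5-bis(tert-butyldimethylsilyloxy)-2,4-bis(3-methylbut-2-en-1-yl)phenoxy]-3-[3-methoxy-5-(3-methylbut-2-en-1-yl)-4-(triisopropylsilyloxy)phenyl]propanoate | COc1cc([C@@H](Oc2cc(O[Si](C)(C)C(C)(C)C)c(CC=C(C)C)c(O[Si](C)(C)C(C)(C)C)c2CC=C(C)C)CC(=O)O[Si](C(C)C)(C(C)C)C(C)C)cc(CC=C(C)C)c1O[Si](C(C)C)(C(C)C)C(C)C
F2 | step 11 | (3S)-3-[3,5-bis(tert-butyldimethylsilyloxy)-2,4-bis(3-methylbut-2-en-1-yl)phenoxy]-3-[3-methoxy-5-(3-methylbut-2-en-1-yl)-4-(triisopropylsilyloxy)phenyl]propanoyl chloride | COc1cc([C@@H](Oc2cc(O[Si](C)(C)C(C)(C)C)c(CC=C(C)C)c(O[Si](C)(C)C(C)(C)C)c2CC=C(C)C)CC(=O)Cl)cc(CC=C(C)C)c1O[Si](C(C)C)(C(C)C)C(C)C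
F3 | step 11 | (2S)-5,7-bis(tert-butyldimethylsilyloxy)-2-[3-methoxy-5-(3-methylbut-2-en-1-yl)-4-(triisopropylsilyloxy)phenyl]-6,8-bis(3-methylbut-2-en-1-yl)chroman-4-one | COc1cc([C@@H]2CC(=O)c3c(O[Si](C)(C)C(C)(C)C)c(CC=C(C)C)c(O[Si](C)(C)C(C)(C)C)c(CC=C(C)C)c3O2)cc(CC=C(C)C)c1O[Si](C(C)C)(C(C)C)C(C)C
F4 | step 10 | (E)-alkenyl(dicyclohexyl)borane from hydroboration of 14 (configuration at the benzylic carbon unchanged) | COc1cc([C@@H](Oc2cc(O[Si](C)(C)C(C)(C)C)c(CC=C(C)C)c(O[Si](C)(C)C(C)(C)C)c2CC=C(C)C)/C=C/B(C3CCCCC3)C3CCCCC3)cc(CC=C(C)C)c1O[Si](C(C)C)(C(C)C)C(C)C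
F5 | step 10 | (3S)-3-[3,5-bis(tert-butyldimethylsilyloxy)-2,4-bis(3-methylbut-2-en-1-yl)phenoxy]-3-[3-methoxy-5-(3-methylbut-2-en-1-yl)-4-(triisopropylsilyloxy)phenyl]propanal | COc1cc([C@@H](Oc2cc(O[Si](C)(C)C(C)(C)C)c(CC=C(C)C)c(O[Si](C)(C)C(C)(C)C)c2CC=C(C)C)CC=O)cc(CC=C(C)C)c1O[Si](C(C)C)(C(C)C)C(C)C
F6 | step 10 | (3S)-3-[3,5-bis(tert-butyldimethylsilyloxy)-2,4-bis(3-methylbut-2-en-1-yl)phenoxy]-3-[3-methoxy-5-(3-methylbut-2-en-1-yl)-4-(triisopropylsilyloxy)phenyl]propanoic acid | COc1cc([C@@H](Oc2cc(O[Si](C)(C)C(C)(C)C)c(CC=C(C)C)c(O[Si](C)(C)C(C)(C)C)c2CC=C(C)C)CC(=O)O)cc(CC=C(C)C)c1O[Si](C(C)C)(C(C)C)C(C)C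
F7 | step 8 | racemic 1-[3-methoxy-5-(3-methylbut-2-en-1-yl)-4-(triisopropylsilyloxy)phenyl]prop-2-yn-1-yl methyl carbonate | COc1cc(C(OC(=O)OC)C#C)cc(CC=C(C)C)c1O[Si](C(C)C)(C(C)C)C(C)C
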